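**Retrosynthetic overview**
1. Target 35 ⇐ O‑TBS precursor 34; its (E)‑ylidene butenolide is unmasked last from the furan in macrocycle 31 (¹O₂ oxidation, then dehydration).
2. Macrocycle 31 ⇐ open‑chain diacetate 30 by a Pd‑catalysed intramolecular furfurylation of the 3(2H)‑furanone enolate (C4–C5 bond, quaternary C4, ten‑membered carbocycle).
3. 30 ⇐ carbinol 23 + side‑chain acid 27; 23 ⇐ ketone 22 (CBS); 22 ⇐ thioester 12 + furylstannane 21 by Pd/Cu ketone synthesis (C7–C8).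
4. 12 ⇐ itaconic anhydride + but‑3‑yn‑2‑ol (Pd acylation, Au furanone formation); 21 ⇐ 3,4‑dibromofuran + 2 CH₂O; 27 ⇐ 4‑methylfuran‑2(5H)‑one.
5. Ring order: 3(2H)‑furanone (step 5) → ten‑membered carbocycle (step 20) → butenolide, from the purchased furan ring (step 21).

Assumption: germacrane atom numbers are used throughout (C1/C2/C3 = furanone C–O, CH, C=O; C4 = C–Me; C5 = ylidene CH; C6/C7/C11/C12 = butenolide; C8 = acyloxy CH; C9 = CH₂; C10 = CH–Me; C13 = CH₂OAc); the target is 4S,8S,10S,5E,2′Z; compounds 9–12, 22, 23 and 28–30 are epimer mixtures at the not‑yet‑fixed carbinol/furanone C4 centre, which is erased in step 20.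

**Step 1**
Reactants: 1 itaconic anhydride
Product: 2 4‑methoxy‑2‑methylidene‑4‑oxobutanoic acid
Conditions: MeOH (neat), 65 °C
Reagents that add atoms: methanol (CO)
Why: Anhydride alcoholysis; MeOH attacks the non‑conjugated, more electrophilic carbonyl, leaving the acrylic acid free.

**Step 2**
Reactants: 2 4‑methoxy‑2‑methylidene‑4‑oxobutanoic acid
Product: 3 (2S)‑4‑methoxy‑2‑methyl‑4‑oxobutanoic acid
Conditions: H₂ (4 bar), [Rh(cod)(Et‑DuPhos)]BF₄ (0.2 mol%, ligand antipode that gives 2S), MeOH, rt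
Reagents that add atoms: none
Why: Rh‑bisphosphine asymmetric hydrogenation of an itaconate half‑ester (chelating substrate, high ee) sets C10 as S.

**Step 3**
Reactants: 4 (±)‑but‑3‑yn‑2‑ol
Product: 5 trimethyl(but‑3‑yn‑2‑yloxy)silane
Conditions: TMSCl, Et₃N, CH₂Cl₂, 0 °C
Reagents that add atoms: chlorotrimethylsilane (C[Si](C)(C)Cl)
Why: Silyl ether formation masks the OH so that only the alkyne terminus is acylated in step 4.

**Step 4**
Reactants: 3 (2S)‑4‑methoxy‑2‑methyl‑4‑oxobutanoic acid; 5 trimethyl(but‑3‑yn‑2‑yloxy)silane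
Product: 9 methyl (3S)‑7‑hydroxy‑3‑methyl‑4‑oxooct‑5‑ynoate, via acid chloride 6 (not isolated), via alkynylzinc chloride 7 (not isolated), via TMS ether 8 (not isolated)
Conditions: 3, (COCl)₂, cat. DMF, CH₂Cl₂, 0 °C→rt, evaporate; 5, n‑BuLi, THF, −78 °C, then ZnCl₂; add 6, Pd(PPh₃)₄ (3 mol%), 0 °C→rt; 1 M HCl/THF work‑up
Reagents that add atoms: none
Why: Negishi acylation (Pd‑catalysed acid chloride–alkynylzinc coupling) forms C1–C2 without amine base, so the α‑stereocentre cannot racemise via a ketene; the TMS ether falls off in the acidic work‑up.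

**Step 5**
Reactants: 9 methyl (3S)‑7‑hydroxy‑3‑methyl‑4‑oxooct‑5‑ynoate
Product: 10 methyl (3S)‑3‑(5‑methyl‑4‑oxo‑4,5‑dihydrofuran‑2‑yl)butanoate
Conditions: (p‑CF₃C₆H₄)₃PAuCl/AgOTf (5 mol%), toluene, rt
Reagents that add atoms: none
Why: Au(I)‑catalysed cycloisomerisation of a 4‑hydroxy‑2‑yn‑1‑one (formal hydration–cyclodehydration) builds the 3(2H)‑furanone ring under neutral conditions.

**Step 6**
Reactants: 10 methyl (3S)‑3‑(5‑methyl‑4‑oxo‑4,5‑dihydrofuran‑2‑yl)butanoate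
Product: 11 (3S)‑3‑(5‑methyl‑4‑oxo‑4,5‑dihydrofuran‑2‑yl)butanoic acid
Conditions: Me₃SnOH, 1,2‑dichloroethane, 70 °C; dilute HCl work‑up
Reagents that add atoms: trimethyltin hydroxide (C[Sn](C)(C)O)
Why: Me₃SnOH ester cleavage is near‑neutral and spares the vinylogous ester of the furanone, which aqueous hydroxide could open.

**Step 7**
Reactants: 11 (3S)‑3‑(5‑methyl‑4‑oxo‑4,5‑dihydrofuran‑2‑yl)butanoic acid
Product: 12 S‑ethyl (3S)‑3‑(5‑methyl‑4‑oxo‑4,5‑dihydrofuran‑2‑yl)butanethioate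
Conditions: EtSH, EDC·HCl, DMAP (10 mol%), CH₂Cl₂, 0 °C→rt
Reagents that add atoms: ethanethiol (CCS)
Why: Steglich‑type thioesterification gives the acyl donor for the neutral ketone synthesis in step 13.

**Step 8**
Reactants: 13 3,4‑dibromofuran
Product: 15 (4‑bromofuran‑3‑yl)methanol, via 3‑bromo‑4‑lithiofuran 14 (not isolated)
Conditions: n‑BuLi (1.0 equiv), Et₂O, −78 °C; CH₂O (g); NH₄Cl
Reagents that add atoms: formaldehyde (C=O)
Why: Mono Br/Li exchange on the symmetric dibromide and hydroxymethylation install C13.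

**Step 9**
Reactants: 15 (4‑bromofuran‑3‑yl)methanol
Product: 16 [(4‑bromofuran‑3‑yl)methoxy]triethylsilane
Conditions: TESCl, imidazole, CH₂Cl₂, 0 °C
Reagents that add atoms: chlorotriethylsilane (CC[Si](Cl)(CC)CC)
Why: Silyl protection removes the alkoxide, which would otherwise direct the next metalation to the wrong α‑position.

**Step 10**
Reactants: 16 [(4‑bromofuran‑3‑yl)methoxy]triethylsilane
Product: 18 {3‑bromo‑4‑[(triethylsilyloxy)methyl]furan‑2‑yl}methanol, via 2‑lithiofuran 17 (not isolated)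
Conditions: LDA, THF, −78 °C; CH₂O (g); NH₄Cl
Reagents that add atoms: formaldehyde (C=O)
Why: LDA deprotonates the furan α‑CH next to bromine (most acidic, as for 3‑bromofuran) and hydroxymethylation installs C5 on C6.

**Step 11**
Reactants: 18 {3‑bromo‑4‑[(triethylsilyloxy)methyl]furan‑2‑yl}methanol
Product: 19 3‑bromo‑2,4‑bis[(triethylsilyloxy)methyl]furan
Conditions: TESCl, imidazole, CH₂Cl₂, 0 °C
Reagents that add atoms: chlorotriethylsilane (CC[Si](Cl)(CC)CC)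
Why: Standard silylation; both primary oxygens now carry the same labile group, removed together in step 18.

**Step 12**
Reactants: 19 3‑bromo‑2,4‑bis[(triethylsilyloxy)methyl]furan
Product: 21 tributyl{2,4‑bis[(triethylsilyloxy)methyl]furan‑3‑yl}stannane, via 3‑lithiofuran 20 (not isolated)
Conditions: t‑BuLi (2.1 equiv), Et₂O, −78 °C; Bu₃SnCl
Reagents that add atoms: tributyltin chloride (CCCC[Sn](Cl)(CCCC)CCCC)
Why: Br/Li exchange and stannylation at −78 °C in ether outrun lithium migration and retro‑Brook silyl shift.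

**Step 13**
Reactants: 12 S‑ethyl (3S)‑3‑(5‑methyl‑4‑oxo‑4,5‑dihydrofuran‑2‑yl)butanethioate; 21 tributyl{2,4‑bis[(triethylsilyloxy)methyl]furan‑3‑yl}stannane
Product: 22 (3S)‑1‑{2,4‑bis[(triethylsilyloxy)methyl]furan‑3‑yl}‑3‑(5‑methyl‑4‑oxo‑4,5‑dihydrofuran‑2‑yl)butan‑1‑one
Conditions: Pd₂(dba)₃ (2.5 mol%), P(2‑furyl)₃ (10 mol%), Cu(I) diphenylphosphinate (1.5 equiv), THF, 50 °C
Reagents that add atoms: none
Why: Liebeskind–Srogl‑type Pd‑catalysed, Cu(I)‑mediated thioester–stannane coupling forms C7–C8 without base, so the acidic furanone C4–H and the ester‑free enone are untouched.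

**Step 14**
Reactants: 22 (3S)‑1‑{2,4‑bis[(triethylsilyloxy)methyl]furan‑3‑yl}‑3‑(5‑methyl‑4‑oxo‑4,5‑dihydrofuran‑2‑yl)butan‑1‑one
Product: 23 (1S,3S)‑1‑{2,4‑bis[(triethylsilyloxy)methyl]furan‑3‑yl}‑3‑(5‑methyl‑4‑oxo‑4,5‑dihydrofuran‑2‑yl)butan‑1‑ol
Conditions: (R)‑Me‑CBS (20 mol%), catecholborane, toluene, −78 °C
Reagents that add atoms: none
Why: Corey–Bakshi–Shibata reduction of the heteroaryl ketone (furyl = large group) gives the 8S carbinol under catalyst control; the less electrophilic vinylogous‑ester carbonyl is not reduced.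

**Step 15**
Reactants: 24 4‑methylfuran‑2(5H)‑one
Product: 25 potassium (2Z)‑4‑hydroxy‑3‑methylbut‑2‑enoate
Conditions: KOH (1.0 equiv), MeOH/H₂O, rt; evaporate
Reagents that add atoms: potassium hydroxide ([K+].[OH-])
Why: Lactone saponification; the Z geometry is inherited from the ring and kept by never acidifying the free hydroxy acid.

**Step 16**
Reactants: 25 potassium (2Z)‑4‑hydroxy‑3‑methylbut‑2‑enoate
Product: 27 (2Z)‑4‑(tert‑butyldimethylsilyloxy)‑3‑methylbut‑2‑enoic acid, via bis‑TBS derivative 26 (not isolated)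
Conditions: TBSCl (2.2 equiv), imidazole, DMF, rt; then THF/H₂O/AcOH, 0 °C
Reagents that add atoms: tert‑butyldimethylsilyl chloride (CC(C)(C)[Si](C)(C)Cl)
Why: Bis‑silylation followed by selective hydrolysis of the labile silyl ester gives the O‑protected Z acid, which cannot relactonise.

**Step 17**
Reactants: 23 (1S,3S)‑1‑{2,4‑bis[(triethylsilyloxy)methyl]furan‑3‑yl}‑3‑(5‑methyl‑4‑oxo‑4,5‑dihydrofuran‑2‑yl)butan‑1‑ol; 27 (2Z)‑4‑(tert‑butyldimethylsilyloxy)‑3‑methylbut‑2‑enoic acid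
Product: 28 (1S,3S)‑1‑{2,4‑bis[(triethylsilyloxy)methyl]furan‑3‑yl}‑3‑(5‑methyl‑4‑oxo‑4,5‑dihydrofuran‑2‑yl)butyl (2Z)‑4‑(tert‑butyldimethylsilyloxy)‑3‑methylbut‑2‑enoate
Conditions: EDC·HCl, DMAP (0.2 equiv), CH₂Cl₂, 0 °C→rt
Reagents that add atoms: none
Why: Steglich esterification acylates the C8 oxygen with retention; no amine base is used, which limits Z→E or deconjugative isomerisation of the enoate.

**Step 18**
Reactants: 28 (the bis‑TES ester of step 17)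
Product: 29 (1S,3S)‑1‑[2,4‑bis(hydroxymethyl)furan‑3‑yl]‑3‑(5‑methyl‑4‑oxo‑4,5‑dihydrofuran‑2‑yl)butyl (2Z)‑4‑(tert‑butyldimethylsilyloxy)‑3‑methylbut‑2‑enoate
Conditions: HF·pyridine, pyridine, THF, 0 °C
Reagents that add atoms: none
Why: Buffered HF cleaves primary TES ethers much faster than the primary TBS ether (standard silyl‑ether selectivity).

**Step 19**
Reactants: 29 (the diol of step 18)
Product: 30 (1S,3S)‑1‑[2,4‑bis(acetoxymethyl)furan‑3‑yl]‑3‑(5‑methyl‑4‑oxo‑4,5‑dihydrofuran‑2‑yl)butyl (2Z)‑4‑(tert‑butyldimethylsilyloxy)‑3‑methylbut‑2‑enoate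
Conditions: Ac₂O, pyridine, 0 °C
Reagents that add atoms: acetic anhydride (CC(=O)OC(C)=O)
Why: One acetylation installs both the C13 acetate of the target and the 2‑furylmethyl leaving group at C5.

**Step 20**
Reactants: 30 (the diacetate of step 19)
Product: 31 (4S,8S,10S)‑macrocyclic furan: carbocycle C1–C10 bridged by the 3(2H)‑furanone oxygen (C1–O–C4), fused at C6–C7 to the furan that carries C13H₂OAc on C11 and H on C12, with the 8‑O‑[(2Z)‑4‑TBSO‑3‑methylbut‑2‑enoyl] ester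
Conditions: Pd₂(dba)₃·CHCl₃ (5 mol%), DACH‑phenyl Trost ligand (12 mol%, both antipodes screened), Cs₂CO₃ (1.5 equiv), toluene, 60 °C, 2 mM, slow addition
Reagents that add atoms: none
Why: Proposed new method: Pd(0) ionises the electron‑rich 2‑furylmethyl acetate (much faster than the 3‑furylmethyl acetate or the secondary ester) to an η³‑furfuryl‑Pd cation, Cs₂CO₃ turns the 2‑methyl‑3(2H)‑furanone into its soft aromatic 3‑furanolate, and outer‑sphere C‑attack at the exocyclic CH₂ re‑aromatises the furan, forms C4–C5, closes the ten‑membered ring and creates the quaternary centre, with the enolate face chosen by the chiral ligand pocket matched to the 8S,10S tether to give 4S; the closest known reactions are Pd‑catalysed asymmetric benzylation of azlactones and oxindoles with (hetero)benzylic esters and Tsuji–Trost macrocyclisation.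

**Step 21**
Reactants: 31 (the macrocyclic furan of step 20)
Product: 34 O‑TBS‑protected target, via furan endoperoxide 32 (not isolated), via hydroxybutenolide 33 (not isolated)
Conditions: O₂, hν (visible), rose bengal (cat.), i‑Pr₂NEt, CH₂Cl₂, −78 °C; then TFAA, 2,6‑lutidine, −78→0 °C
Reagents that add atoms: oxygen (O=O)
Why: Furan [4+2] photooxygenation and base‑induced endoperoxide fragmentation (Kornblum–DeLaMare type; the only α‑H, at C12, fixes C12 as the carbonyl) give the 5‑hydroxybutenolide, and protoanemonin‑type dehydration of this pseudo‑acid can only lose a C5 proton, giving the cis‑in‑ring (heliangolide‑type) exocyclic alkene, i.e. the 5E ylidene.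

**Step 22**
Reactants: 34 O‑TBS‑protected target
Product: 35 CNP0269057.1
Conditions: HF·pyridine, pyridine, THF, 0 °C→rt
Reagents that add atoms: none
Why: Mildly acidic fluoride desilylation frees the side‑chain alcohol without base, so the allylic acetate, the ylidene butenolide and the Z‑hydroxy‑enoate (prone to lactonise) survive.

**Compound list**
1 | itaconic anhydride | C=C1CC(=O)OC1=O | starting material
2 | 4‑methoxy‑2‑methylidene‑4‑oxobutanoic acid | C=C(CC(=O)OC)C(=O)O | intermediate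
3 | (2S)‑4‑methoxy‑2‑methyl‑4‑oxobutanoic acid | C[C@@H](CC(=O)OC)C(=O)O | intermediate
4 | (±)‑but‑3‑yn‑2‑ol | CC(O)C#C | starting material
5 | trimethyl(but‑3‑yn‑2‑yloxy)silane | CC(O[Si](C)(C)C)C#C | intermediate
6 | methyl (3S)‑4‑chloro‑3‑methyl‑4‑oxobutanoate | C[C@@H](CC(=O)OC)C(=O)Cl | intermediate (not isolated)
7 | [3‑(trimethylsilyloxy)but‑1‑ynyl]zinc chloride | CC(O[Si](C)(C)C)C#C[Zn]Cl | intermediate (not isolated)
8 | methyl (3S)‑3‑methyl‑4‑oxo‑7‑(trimethylsilyloxy)oct‑5‑ynoate | C[C@@H](CC(=O)OC)C(=O)C#CC(C)O[Si](C)(C)C | intermediate (not isolated)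
9 | methyl (3S)‑7‑hydroxy‑3‑methyl‑4‑oxooct‑5‑ynoate | C[C@@H](CC(=O)OC)C(=O)C#CC(C)O | intermediate
10 | methyl (3S)‑3‑(5‑methyl‑4‑oxo‑4,5‑dihydrofuran‑2‑yl)butanoate | C[C@@H](CC(=O)OC)C1=CC(=O)C(C)O1 | intermediate
11 | (3S)‑3‑(5‑methyl‑4‑oxo‑4,5‑dihydrofuran‑2‑yl)butanoic acid | C[C@@H](CC(=O)O)C1=CC(=O)C(C)O1 | intermediate
12 | S‑ethyl (3S)‑3‑(5‑methyl‑4‑oxo‑4,5‑dihydrofuran‑2‑yl)butanethioate | C[C@@H](CC(=O)SCC)C1=CC(=O)C(C)O1 | intermediate
13 | 3,4‑dibromofuran | Brc1cocc1Br | starting material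
14 | 3‑bromo‑4‑lithiofuran | [Li]c1cocc1Br | intermediate (not isolated)
15 | (4‑bromofuran‑3‑yl)methanol | OCc1cocc1Br | intermediate
16 | [(4‑bromofuran‑3‑yl)methoxy]triethylsilane | CC[Si](CC)(CC)OCc1cocc1Br | intermediate
17 | {3‑bromo‑4‑[(triethylsilyloxy)methyl]furan‑2‑yl}lithium | CC[Si](CC)(CC)OCc1coc([Li])c1Br | intermediate (not isolated)
18 | {3‑bromo‑4‑[(triethylsilyloxy)methyl]furan‑2‑yl}methanol | CC[Si](CC)(CC)OCc1coc(CO)c1Br | intermediate
19 | 3‑bromo‑2,4‑bis[(triethylsilyloxy)methyl]furan | CC[Si](CC)(CC)OCc1coc(CO[Si](CC)(CC)CC)c1Br | intermediate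
20 | {2,4‑bis[(triethylsilyloxy)methyl]furan‑3‑yl}lithium | CC[Si](CC)(CC)OCc1coc(CO[Si](CC)(CC)CC)c1[Li] | intermediate (not isolated)
21 | tributyl{2,4‑bis[(triethylsilyloxy)methyl]furan‑3‑yl}stannane | CC[Si](CC)(CC)OCc1coc(CO[Si](CC)(CC)CC)c1[Sn](CCCC)(CCCC)CCCC | intermediate
22 | (3S)‑1‑{2,4‑bis[(triethylsilyloxy)methyl]furan‑3‑yl}‑3‑(5‑methyl‑4‑oxo‑4,5‑dihydrofuran‑2‑yl)butan‑1‑one | C[C@@H](CC(=O)c1c(CO[Si](CC)(CC)CC)occ1CO[Si](CC)(CC)CC)C1=CC(=O)C(C)O1 | intermediate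
23 | (1S,3S)‑1‑{2,4‑bis[(triethylsilyloxy)methyl]furan‑3‑yl}‑3‑(5‑methyl‑4‑oxo‑4,5‑dihydrofuran‑2‑yl)butan‑1‑ol | C[C@@H](C[C@H](O)c1c(CO[Si](CC)(CC)CC)occ1CO[Si](CC)(CC)CC)C1=CC(=O)C(C)O1 | intermediate
24 | 4‑methylfuran‑2(5H)‑one | CC1=CC(=O)OC1 | starting material
25 | potassium (2Z)‑4‑hydroxy‑3‑methylbut‑2‑enoate | [K+].[O-]C(=O)/C=C(/C)CO | intermediate
26 | tert‑butyldimethylsilyl (2Z)‑4‑(tert‑butyldimethylsilyloxy)‑3‑methylbut‑2‑enoate | CC(C)(C)[Si](C)(C)OC(=O)/C=C(/C)CO[Si](C)(C)C(C)(C)C | intermediate (not isolated)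
27 | (2Z)‑4‑(tert‑butyldimethylsilyloxy)‑3‑methylbut‑2‑enoic acid | OC(=O)/C=C(/C)CO[Si](C)(C)C(C)(C)C | intermediate
28 | (1S,3S)‑1‑{2,4‑bis[(triethylsilyloxy)methyl]furan‑3‑yl}‑3‑(5‑methyl‑4‑oxo‑4,5‑dihydrofuran‑2‑yl)butyl (2Z)‑4‑(TBSO)‑3‑methylbut‑2‑enoate | C[C@@H](C[C@H](OC(=O)/C=C(/C)CO[Si](C)(C)C(C)(C)C)c1c(CO[Si](CC)(CC)CC)occ1CO[Si](CC)(CC)CC)C1=CC(=O)C(C)O1 | intermediate
29 | (1S,3S)‑1‑[2,4‑bis(hydroxymethyl)furan‑3‑yl]‑3‑(5‑methyl‑4‑oxo‑4,5‑dihydrofuran‑2‑yl)butyl (2Z)‑4‑(TBSO)‑3‑methylbut‑2‑enoate | C[C@@H](C[C@H](OC(=O)/C=C(/C)CO[Si](C)(C)C(C)(C)C)c1c(CO)occ1CO)C1=CC(=O)C(C)O1 | intermediate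
30 | (1S,3S)‑1‑[2,4‑bis(acetoxymethyl)furan‑3‑yl]‑3‑(5‑methyl‑4‑oxo‑4,5‑dihydrofuran‑2‑yl)butyl (2Z)‑4‑(TBSO)‑3‑methylbut‑2‑enoate | C[C@@H](C[C@H](OC(=O)/C=C(/C)CO[Si](C)(C)C(C)(C)C)c1c(COC(C)=O)occ1COC(C)=O)C1=CC(=O)C(C)O1 | intermediate
31 | (4S,8S,10S)‑macrocyclic furan (furanone‑bridged ten‑membered carbocycle fused to the 11‑acetoxymethyl furan, 8‑O‑side‑chain ester, TBS ether) | CC(=O)OCc1c2c(C[C@]3(C)OC(=CC3=O)[C@@H](C)C[C@@H]2OC(=O)/C=C(/C)CO[Si](C)(C)C(C)(C)C)oc1 | intermediate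
32 | 6,12‑endoperoxide of 31 | CC(=O)OCC1=C2C3(C[C@]4(C)OC(=CC4=O)[C@@H](C)C[C@@H]2OC(=O)/C=C(/C)CO[Si](C)(C)C(C)(C)C)OOC1O3 | intermediate (not isolated)
33 | 6‑hydroxy‑butenolide (pseudo‑acid; C6 epimers) | CC(=O)OCC1=C2C(O)(C[C@]3(C)OC(=CC3=O)[C@@H](C)C[C@@H]2OC(=O)/C=C(/C)CO[Si](C)(C)C(C)(C)C)OC1=O | intermediate (not isolated)
34 | O‑TBS ether of the target (4S,8S,10S,5E,2′Z) | CC(=O)OCC1=C2/C(=C\[C@]3(C)OC(=CC3=O)[C@@H](C)C[C@@H]2OC(=O)/C=C(/C)CO[Si](C)(C)C(C)(C)C)OC1=O | intermediate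
35 | CNP0269057.1: (4S,8S,10S,5E)‑13‑acetoxy‑8‑[(2Z)‑4‑hydroxy‑3‑methylbut‑2‑enoyloxy]‑1,4‑epoxy‑3‑oxogermacra‑1,5,7(11)‑trien‑12,6‑olide | CC(=O)OCC1=C2/C(=C\[C@]3(C)OC(=CC3=O)[C@@H](C)C[C@@H]2OC(=O)/C=C(/C)CO)OC1=O | target

**Step count**
Total steps: 22. Longest linear sequence: 14 (steps 1, 2, 4–7, 13, 14, 17–22). The furan branch (steps 8–12), the alkyne step 3 and the side‑chain steps 15–16 run in parallel.

**Steps most likely to fail**

Step 20 (the proposed new macrocyclising furfurylation; risks are O‑alkylation, oligomerisation and the wrong C4 epimer). The fallback uses known chemistry and sets out from 30. TMSBr in CH₂Cl₂ at −40 °C exchanges only the easily ionised 2‑furylmethyl acetate and gives (1S,3S)‑1‑[4‑(acetoxymethyl)‑2‑(bromomethyl)furan‑3‑yl]‑3‑(5‑methyl‑4‑oxo‑4,5‑dihydrofuran‑2‑yl)butyl (2Z)‑4‑(TBSO)‑3‑methylbut‑2‑enoate F4, used crude. Slow addition of F4 to Cs₂CO₃ in MeCN (1 mM, rt) gives the classical intramolecular SN2 C‑alkylation of the 3(2H)‑furanone enolate under substrate control. The C4 epimers are separated, and the route is rejoined at 31.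

Step 21 (over‑oxidation by singlet oxygen, or ring opening of the furanone during dehydration). The fallback sets out from 31. DMDO in acetone at −20 °C opens the furan to the (Z)‑6‑oxo‑12‑al keto‑enal F5. Pinnick oxidation (NaClO₂, NaH₂PO₄, 2‑methyl‑2‑butene) gives the keto acid, which closes spontaneously to the pseudo‑acid; the route is rejoined at 33 and the TFAA dehydration carried out on isolated material.

Step 13 (slow transmetalation of the doubly ortho‑substituted stannane). The fallback sets out from 21 and 12. Iododestannylation of 21 (I₂, CH₂Cl₂, 0 °C) gives 3‑iodo‑2,4‑bis[(triethylsilyloxy)methyl]furan F1. Fukuyama reduction of 12 (Et₃SiH, Pd/C, acetone) gives (3S)‑3‑(5‑methyl‑4‑oxo‑4,5‑dihydrofuran‑2‑yl)butanal F2. Nozaki–Hiyama–Kishi coupling of F1 with F2 (CrCl₂, cat. NiCl₂, DMF) gives the C8‑epimeric carbinol (3S)‑1‑{2,4‑bis[(triethylsilyloxy)methyl]furan‑3‑yl}‑3‑(5‑methyl‑4‑oxo‑4,5‑dihydrofuran‑2‑yl)butan‑1‑ol F3. Dess–Martin oxidation of F3 returns to ketone 22.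

**Further compounds**
F1 | step 13 | 3‑iodo‑2,4‑bis[(triethylsilyloxy)methyl]furan | CC[Si](CC)(CC)OCc1coc(CO[Si](CC)(CC)CC)c1I
F2 | step 13 | (3S)‑3‑(5‑methyl‑4‑oxo‑4,5‑dihydrofuran‑2‑yl)butanal | C[C@@H](CC=O)C1=CC(=O)C(C)O1
F3 | step 13 | (3S)‑1‑{2,4‑bis[(triethylsilyloxy)methyl]furan‑3‑yl}‑3‑(5‑methyl‑4‑oxo‑4,5‑dihydrofuran‑2‑yl)butan‑1‑ol (C1 epimers) | C[C@@H](CC(O)c1c(CO[Si](CC)(CC)CC)occ1CO[Si](CC)(CC)CC)C1=CC(=O)C(C)O1
F4 | step 20 | (1S,3S)‑1‑[4‑(acetoxymethyl)‑2‑(bromomethyl)furan‑3‑yl]‑3‑(5‑methyl‑4‑oxo‑4,5‑dihydrofuran‑2‑yl)butyl (2Z)‑4‑(TBSO)‑3‑methylbut‑2‑enoate | C[C@@H](C[C@H](OC(=O)/C=C(/C)CO[Si](C)(C)C(C)(C)C)c1c(CBr)occ1COC(C)=O)C1=CC(=O)C(C)O1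
F5 | step 21 | (4S,8S,10S)‑(Z)‑6‑oxo‑12‑al keto‑enal from oxidative opening of the furan of 31 | CC(=O)OC/C(C=O)=C1/C(=O)C[C@]2(C)OC(=CC2=O)[C@@H](C)C[C@@H]1OC(=O)/C=C(/C)CO[Si](C)(C)C(C)(C)C
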